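Atom numbers are labdane numbers throughout: C1–C10 for the decalin, C11–C16 for the side chain (C16 is the methyl on C13), C17 on C8, C18/C19 on C4, C20 on C10. Labdane names refer to the normal series (5α-H, 9α-H, 10β-CH3).

## The problem

Target 30 is a labdane: a trans-fused decalin (rings A and B) whose C9 carries a six-carbon chain ending in a methyl ester. It has six stereocenters, five contiguous on ring B (C5, C6, C8, C9, C10) and one remote (C13); C10 is quaternary and C8 a fully substituted carbinol, and the two flank C9, so the bonds around C9 are the crowded ones. C13 lies four bonds from the ring and cannot be controlled from it; it has to come from the chiral pool, and the ring must then be built in the matching absolute sense. Inside the ring the control is hierarchical: once C9 and C10 exist, C5 is epimerisable whenever C6 is a ketone, and the axial methyl groups on C4 and C10 shield the β face, so reagents reach C6 and C8 from the α face, which is what the 6β-oxygen and the 8α-hydroxyl require. The fragile features are the tertiary 8-alcohol (acid-induced dehydration), the axial 6β-acetate, which must be installed next to that alcohol, and the methyl ester, which cannot pass through enolate or hydride steps and is therefore carried as a silyl ether. The feature that opens the key step is that C7 is a methylene between the oxygen-bearing C6 and C8, and C8 carries the one-carbon branch C17. With a ketone at C6, C7 is a nucleophile; with a terminal alkyne C8≡C17, C8 is an electrophile; joining C7 to C8 closes ring B and leaves the exocyclic methylene from which the 8α-ol and its methyl arise.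

## Retrosynthesis

Ester, acetate and silyl ether (30 ← 29 ← 28 ← 27). No skeletal bond is cut. The C15 ester is traced to a primary alcohol kept as its silyl ether, because an ester at C15 would not survive the enolisation and hydride steps earlier in the route. The forward steps must only oxidise a primary alcohol next to a tertiary one and an acetate.

C6–O and C8–O (27 ← 26 ← 24 ← 23). Both oxygen stereocenters are traced to keto alkene 23: the 8α-ol and its methyl come from the 8(17)-alkene by α-face epoxidation and hydride opening at C17, and the 6β-ol comes from α-face hydride addition to the C6 ketone. Epoxidation is placed before reduction, since a free 6β-hydroxyl could steer the peracid to the β face. One hydride step then sets both centers, and the acetate goes onto the only secondary alcohol (26 → 27).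

C7–C8, the key cut (23 ← 22). Opening ring B between C7 and C8 gives the monocyclic silyl enol ether 22 with a terminal alkyne on C9. An aldol between a C6 ketone and a C8 aldehyde would make the same bond, but it would lack C17 and leave a C8 carbonyl to which a methyl nucleophile is expected to add from the α face, giving the wrong C8 epimer. The alkyne version brings C17 with it and delivers C8 as an sp2 carbon whose oxygen is added later from the correct face. The precursor 22 is much simpler: its stereocenters C5, C9 and C10 sit on or next to ring A. The forward reaction must be regioselective (6-exo over 7-endo) and must not move the new alkene into conjugation.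

Enol ether and alkyne (22 ← 21 ← 20 ← 18 + 19). The enol ether comes from methyl ketone 21 and the alkyne from a C8 aldehyde by one-carbon homologation with 19. A C6 ketone and a C8 aldehyde must never be present together, because C7 would add to C8 by aldol. C6 is therefore kept as an alcohol, tied to the C8 aldehyde as δ-lactol 18, and is oxidised only after the alkyne is in place (20 → 21). In the lactol C9 is α to a latent formyl group, which offers a second chance to correct that center by equilibration.

C6–O and C5–H (18 ← 17 ← 15). The C6 oxygen and the C5 hydrogen are traced to the ethylidene group of acid 15 by hydroboration–oxidation. Borane reduces the carboxylic acid in the same operation, and the resulting 1,5-diol 17 is oxidised at its primary hydroxyl only, which gives the lactol directly at the oxidation level that the homologation needs. The forward steps must deliver hydrogen to C5 from the face away from the axial methyls and must stop the oxidation before the lactone.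

C9–C10 (15 ← 12). The bond between the quaternary C10 and C9 is cut by an Ireland–Claisen rearrangement of allylic ester 12. An intermolecular alkylation or conjugate addition would have to create a quaternary carbon next to a gem-dimethyl group; the [3,3] shift is intramolecular, moves chirality from the carbinol carbon to C10, and sets C9 through the ketene acetal geometry. The carbinol carbon and its methyl become C6 and C7. The forward reaction requires a chair transition state and a (Z)-ketene acetal.

Ester C–O (12 ← 4 + 11). The route is convergent here: carbinol 4 carries ring A, acid 11 carries the whole side chain with C13.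

Carbinol 4 (4 ← 3 ← 2 ← 1). The single stereocenter of 4 is set by catalytic enantioselective reduction of methyl ketone 3, made from β-cyclocitral 1 by methyl addition and oxidation.

Acid 11 (11 ← 9 ← 8 ← 6 ← 5). C1–C6 of (S)-citronellol 5 map onto C15–C9, with the citronellol stereocenter becoming C13. Ozonolysis removes the isopropylidene carbon, and the missing C8 is added by carboxylation of the Grignard reagent 10 made from bromide 9.

## Roads not taken

Alternative 1: The cut is at C5–C6 and C9–C10, made together by a [2+2] cycloaddition, with ring B completed afterwards by ring expansion. Amide A1, which carries the side chain and an isopropenyl group on the future C9, would be activated with Tf2O and 2,6-di-tert-butylpyridine and added in its keteniminium form across the ring A alkene A2; hydrolysis would give the cis-fused cyclobutanone A3. The merits are real: ring A comes from a trivial alkene, the whole side chain arrives in one piece, C10 is made in the same step as C5–C6, and the configuration of C9 does not matter because that carbon becomes sp2 on ring expansion. The weak points for this target are several. The union must create two adjacent fully substituted carbons between a disubstituted keteniminium and a hindered trisubstituted alkene. Nothing in A1 or A2 relates the new C5/C10 pair to the remote C13, so a mixture of diastereomers is expected. The cis ring fusion must later be inverted. The ring expansion (reduction of the carbonyl, then an alkoxide-accelerated 1,3-shift of C6 to the isopropenyl terminus) leaves a tetrasubstituted C8=C9 alkene, to which the 8α-hydroxyl and the 9α-hydrogen must be added syn and regioselectively. In step count to a bicyclic skeleton this road is clearly shorter than the chosen plan. Against that, the chosen plan gives every ring stereocenter a defined source and reaches C8 as an exocyclic alkene with a predictable face.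

Alternative 2: The cut is at C8–C9. Keto enoate A4 would be treated with SmI2 (divalent samarium), HMPA and tert-butanol; the ketyl of the C8 methyl ketone would add 6-exo-trig to C9 of the enoate and give hydroxy ester A5. This road is better than the chosen one in two respects. The tertiary alcohol at C8, with its methyl, is formed directly and together with C9, without an epoxidation and hydride sequence, and ketyl–olefin closures of this ring size are more widely used than the 6-exo-dig gold closure. The C6 oxygen is also present from the start. The weak points are that the acceptor carbon is attached to the quaternary C10, that A5 is a γ-hydroxy ester expected to lactonise, and that the C6 carbinol of A4 is an exocyclic stereocenter that must be set without help from a ring. The decisive point is that A5 stops at C12: the five remaining carbons, with the C13 stereocenter, must be attached afterwards through a hindered position. The chosen plan has the complete chain and C13 in place before ring B is closed, so only functional-group changes follow the key step.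

Alternative 3: The cut is at C7–C8 and C9–C10, a Diels–Alder disconnection of ring B. Siloxydiene A6 (the silyl dienol ether of ketone 3) and the pantolactone allenoate A7 would combine under EtAlCl2 to give A8, with ring B closed as its C6 silyl enol ether and the 8(17)-methylene in place. In convergence and in step count to the bicyclic core this road is better than the chosen one: A6 is one step from an intermediate of the present route, the product has the same oxidation pattern as 23, and the auxiliary sets the absolute configuration without a separate enantioselective step. The weak points are the diene, whose terminus C10 is fully substituted and whose s-cis form is disfavoured by the gem-dimethyl group; the Lewis acid, which may divert the reaction to a stepwise Michael addition or cleave the dienol ether; and the endo/exo ratio, which decides C9 relative to C10. As in Alternative 2, only C11 of the side chain is present, and C9 in A8 is α to an ester and allylic, so it is easily lost while C12–C16 and C13 are added. The chosen plan closes ring B intramolecularly, so it does not depend on the reactivity of a hindered diene, and it carries C13 from the chiral pool from the first step of its side-chain branch.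

Key step: step 15

Assumption: the Ireland–Claisen rearrangement of 12 is taken to pass through a chair transition state with the carbinol methyl pseudo-equatorial; the (R) configuration chosen for 4 follows from this model.

Remark: δ-lactol 18 and its open-chain 6-hydroxy-8-aldehyde form are ring–chain tautomers of one compound, which is drawn and numbered as the lactol.

## Steps

Step 1
Reactants: 1 β-cyclocitral
Product: 2 rac-1-(2,6,6-trimethylcyclohex-1-en-1-yl)ethan-1-ol
Conditions: MeMgBr, Et2O, 0 °C; aq. NH4Cl
Reagents that add atoms: methylmagnesium bromide, C[Mg]Br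
Why: Grignard 1,2-addition to a hindered enal; the racemate is acceptable because the carbinol center is reset in steps 2 and 3.

Step 2
Reactants: 2 rac-1-(2,6,6-trimethylcyclohex-1-en-1-yl)ethan-1-ol
Product: 3 1-(2,6,6-trimethylcyclohex-1-en-1-yl)ethan-1-one
Conditions: Dess–Martin periodinane, CH2Cl2, 0 °C → rt
Reagents that add atoms: none
Why: Dess–Martin oxidation of a secondary allylic alcohol under near-neutral conditions, which avoids ionisation of the allylic system.

Step 3
Reactants: 3 1-(2,6,6-trimethylcyclohex-1-en-1-yl)ethan-1-one
Product: 4 (R)-1-(2,6,6-trimethylcyclohex-1-en-1-yl)ethan-1-ol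
Conditions: (S)-2-methyl-CBS-oxazaborolidine (cat.), BH3·SMe2, THF, −20 °C; MeOH
Reagents that add atoms: none
Why: Corey–Bakshi–Shibata reduction; the trisubstituted cyclohexenyl group is the large substituent and methyl the small one, so the (S)-catalyst should give the (R)-carbinol, as it does with aryl and alkenyl methyl ketones.

Step 4
Reactants: 5 (S)-citronellol
Product: 6 (S)-tert-butyl[(3,7-dimethyloct-6-en-1-yl)oxy]dimethylsilane
Conditions: TBSCl, imidazole, DMF, rt
Reagents that add atoms: tert-butyldimethylsilyl chloride, CC(C)(C)[Si](C)(C)Cl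
Why: Standard silylation of a primary alcohol; this ether stands in for the C15 ester until step 19.

Step 5
Reactants: 6 (S)-tert-butyl[(3,7-dimethyloct-6-en-1-yl)oxy]dimethylsilane
Product: 8 (S)-6-[(tert-butyldimethylsilyl)oxy]-4-methylhexan-1-ol, via aldehyde 7 (not isolated)
Conditions: O3, CH2Cl2/MeOH, −78 °C; NaBH4, −78 °C → rt
Reagents that add atoms: ozone, [O-][O+]=O
Why: Ozonolysis of the trisubstituted alkene with reductive work-up; the aldehyde carbon is the future C9 and the stereocenter (future C13) is untouched.

Step 6
Reactants: 8 (S)-6-[(tert-butyldimethylsilyl)oxy]-4-methylhexan-1-ol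
Product: 9 (S)-[(6-bromo-3-methylhexyl)oxy](tert-butyl)dimethylsilane
Conditions: CBr4, PPh3, CH2Cl2, 0 °C
Reagents that add atoms: carbon tetrabromide, BrC(Br)(Br)Br
Why: Appel bromination of a primary alcohol under neutral conditions that leave the silyl ether intact.

Step 7
Reactants: 9 (S)-[(6-bromo-3-methylhexyl)oxy](tert-butyl)dimethylsilane
Product: 11 (S)-7-[(tert-butyldimethylsilyl)oxy]-5-methylheptanoic acid, via Grignard reagent 10 (not isolated)
Conditions: Mg, THF, 40 °C; CO2, −78 °C → rt; 1 M HCl, 0 °C
Reagents that add atoms: carbon dioxide, O=C=O; magnesium, [Mg] (held only by 10)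
Why: Carboxylation of a primary alkylmagnesium bromide adds the one carbon (C8) that citronellol lacks; brief cold acidification frees the acid without cleaving the silyl ether.

Step 8
Reactants: 4 (R)-1-(2,6,6-trimethylcyclohex-1-en-1-yl)ethan-1-ol; 11 (S)-7-[(tert-butyldimethylsilyl)oxy]-5-methylheptanoic acid
Product: 12 (R)-1-(2,6,6-trimethylcyclohex-1-en-1-yl)ethyl (S)-7-[(tert-butyldimethylsilyl)oxy]-5-methylheptanoate
Conditions: DCC, DMAP, CH2Cl2, 0 °C → rt
Reagents that add atoms: none
Why: Steglich esterification; acyl transfer through the acylpyridinium ion acylates the hindered allylic alcohol without acid, so the carbinol center is not ionised.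

Step 9
Reactants: 12 (R)-1-(2,6,6-trimethylcyclohex-1-en-1-yl)ethyl (S)-7-[(tert-butyldimethylsilyl)oxy]-5-methylheptanoate
Product: 15 (2R,5S)-7-[(tert-butyldimethylsilyl)oxy]-2-[(1R,2E)-2-ethylidene-1,3,3-trimethylcyclohexyl]-5-methylheptanoic acid, via silyl ketene acetal 13 (not isolated), via silyl ester 14 (not isolated)
Conditions: LiN(iPr)2, THF/DMPU, −78 °C; TBSCl, −78 °C → 65 °C; 1 M HCl, THF, 0 °C
Reagents that add atoms: tert-butyldimethylsilyl chloride, CC(C)(C)[Si](C)(C)Cl (its silyl group is held by 13 and 14 and lost on hydrolysis)
Why: Ireland–Claisen rearrangement: enolisation in the presence of DMPU should give the (Z)-silyl ketene acetal 13, which rearranges through a chair with the carbinol methyl and the C11 chain both pseudo-equatorial. Chirality passes from the (R)-carbinol carbon to the quaternary C10 and the ketene acetal geometry sets C9, both as in the target, while the former carbinol carbon becomes the (E)-ethylidene; mild acid hydrolysis of silyl ester 14 frees the acid.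

Step 10
Reactants: 15 (2R,5S)-7-[(tert-butyldimethylsilyl)oxy]-2-[(1R,2E)-2-ethylidene-1,3,3-trimethylcyclohexyl]-5-methylheptanoic acid
Product: 17 (2R,5S)-7-[(tert-butyldimethylsilyl)oxy]-2-{(1R,2S)-2-[(1R)-1-hydroxyethyl]-1,3,3-trimethylcyclohexyl}-5-methylheptan-1-ol, via alkylborane 16 (not isolated)
Conditions: BH3·THF (excess), THF, 0 → 40 °C; NaOH, H2O2, 0 °C → rt
Reagents that add atoms: hydrogen peroxide, OO; borane–tetrahydrofuran, B.C1CCOC1 (boron is held only by 16)
Why: Borane reduces the carboxylic acid to the C8 alcohol and hydroborates the trisubstituted alkene with boron on the less substituted C6; oxidation proceeds with retention. Hydrogen should reach C5 from the face opposite the axial methyls on C4 and C10, which gives the C5 configuration of the target; the C6 carbinol configuration is of no consequence because C6 becomes a ketone in step 13.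

Step 11
Reactants: 17 (2R,5S)-7-[(tert-butyldimethylsilyl)oxy]-2-{(1R,2S)-2-[(1R)-1-hydroxyethyl]-1,3,3-trimethylcyclohexyl}-5-methylheptan-1-ol
Product: 18 15-[(tert-butyldimethylsilyl)oxy]-6,8-epoxy-17-nor-7,8-secolabdan-8-ol (δ-lactol)
Conditions: TEMPO (cat.), N-chlorosuccinimide (1.1 equiv), Bu4NCl, CH2Cl2/aq. NaHCO3–K2CO3 buffer (pH 8.6), rt
Reagents that add atoms: none
Why: Oxoammonium (TEMPO-mediated) oxidation under buffered two-phase conditions is selective for the primary C8 hydroxyl over secondary ones, and the hydroxy aldehyde closes at once onto the C6 hydroxyl as the δ-lactol. The hemiacetal carbinol is secondary and hindered, so with one equivalent of oxidant the reaction should stop at the lactol, the oxidation level that step 12 needs. Holding C6 as the lactol oxygen keeps a C6 ketone and a C8 aldehyde from ever being present together.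

Step 12
Reactants: 18 15-[(tert-butyldimethylsilyl)oxy]-6,8-epoxy-17-nor-7,8-secolabdan-8-ol (δ-lactol); 19 dimethyl (1-diazo-2-oxopropyl)phosphonate
Product: 20 (5S,6R,9S,10R,13S)-15-[(tert-butyldimethylsilyl)oxy]-7,8-secolabd-8(17)-yn-6-ol
Conditions: 19, K2CO3, MeOH, 0 °C → rt
Reagents that add atoms: none
Why: Ohira–Bestmann (Seyferth–Gilbert) homologation: the lactol reacts through its open hydroxy-aldehyde form with the diazomethylphosphonate anion released from 19 by methanolysis, which adds C17 as the terminal alkyne carbon and frees the C6 hydroxyl; lactols are established substrates for this homologation. The carbonate conditions are mild and the aldehyde is trapped as it is released, so C9 is expected to hold.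

Step 13
Reactants: 20 (5S,6R,9S,10R,13S)-15-[(tert-butyldimethylsilyl)oxy]-7,8-secolabd-8(17)-yn-6-ol
Product: 21 (5S,9S,10R,13S)-15-[(tert-butyldimethylsilyl)oxy]-7,8-secolabd-8(17)-yn-6-one
Conditions: Dess–Martin periodinane, CH2Cl2, rt
Reagents that add atoms: none
Why: Dess–Martin oxidation of the hindered secondary alcohol to the methyl ketone; the terminal alkyne and the silyl ether are inert.

Step 14
Reactants: 21 (5S,9S,10R,13S)-15-[(tert-butyldimethylsilyl)oxy]-7,8-secolabd-8(17)-yn-6-one
Product: 22 (5S,9S,10R,13S)-6,15-bis[(tert-butyldimethylsilyl)oxy]-7,8-secolabd-6-en-8(17)-yne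
Conditions: TBSOTf, Et3N, CH2Cl2, −78 → 0 °C
Reagents that add atoms: tert-butyldimethylsilyl trifluoromethanesulfonate, CC(C)(C)[Si](C)(C)OS(=O)(=O)C(F)(F)F
Why: Soft enolisation gives the silyl enol ether on the methyl side (C6=C7), because the only other α-hydrogen, on C5, is flanked by two quaternary carbons; the alkyne C–H is not silylated at low temperature.

Step 15
Reactants: 22 (5S,9S,10R,13S)-6,15-bis[(tert-butyldimethylsilyl)oxy]-7,8-secolabd-6-en-8(17)-yne
Product: 23 (13S)-15-[(tert-butyldimethylsilyl)oxy]labd-8(17)-en-6-one
Conditions: Ph3PAuNTf2 (5 mol%), CH2Cl2/MeOH (10:1), rt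
Reagents that add atoms: none
Why: The cationic monovalent gold complex binds the terminal alkyne of 22, and the terminal enol ether carbon C7 attacks the internal alkyne carbon C8 anti to the metal, giving a vinylgold species and a silyloxocarbenium ion. Methanol takes the silyl group, and the proton released cleaves the C17–Au bond, leaving the C6 ketone and the exocyclic 8(17)-methylene. The closest known reaction type is the gold-catalysed carbocyclisation of silyl enol ethers onto alkynes (Conia-ene type), known mostly in the 5-exo mode and less often in the 6-exo mode used here. Ring B closes 6-exo-dig through a chair in which the C5–C6 and C10–C9 bonds are both equatorial on ring A, so the trans ring fusion is preformed. No stereocenter is created: C9 and C10 come from step 9 and C5 from step 10, and C5, now α to the ketone, can be equilibrated with base to the trans-fused isomer if needed. The selectivity required is regiochemical: exo attack at C8 over 7-endo attack at C17 is secured by the polarisation of the gold-bound terminal alkyne and the smaller ring, and the nucleophile can only be C7 because step 14 places the enol double bond there. Methanol is kept to a small proportion and the reaction time short, so that protodesilylation of 22 and migration of the new alkene into conjugation do not compete.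

Step 16
Reactants: 23 (13S)-15-[(tert-butyldimethylsilyl)oxy]labd-8(17)-en-6-one
Product: 24 (13S)-15-[(tert-butyldimethylsilyl)oxy]-8α,17-epoxylabdan-6-one
Conditions: mCPBA, NaHCO3, CH2Cl2, 0 °C
Reagents that add atoms: 3-chloroperbenzoic acid, OOC(=O)c1cccc(Cl)c1
Why: Prilezhaev epoxidation of the 1,1-disubstituted alkene; the peracid should approach C8 from the α face because the axial β direction is blocked by the syn-axial C10 methyl, so the oxygen ends α. The hindered ketone is much slower in Baeyer–Villiger oxidation under cold buffered conditions.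

Step 17
Reactants: 24 (13S)-15-[(tert-butyldimethylsilyl)oxy]-8α,17-epoxylabdan-6-one
Product: 26 (13S)-15-[(tert-butyldimethylsilyl)oxy]labdane-6β,8α-diol, via epoxy alcohol 25 (not isolated)
Conditions: LiAlH4, THF, −78 °C → rt
Reagents that add atoms: none
Why: Hydride adds to the C6 ketone from the α face, because the β face carries the axial C4 and C10 methyls and the C17 methylene, giving the axial 6β-alcohol 25. On warming, hydride opens the spiro-epoxide at the primary C17, which leaves the 8α tertiary alcohol and turns C17 into the methyl; both configurations are substrate-controlled.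

Step 18
Reactants: 26 (13S)-15-[(tert-butyldimethylsilyl)oxy]labdane-6β,8α-diol
Product: 27 (13S)-6β-acetoxy-15-[(tert-butyldimethylsilyl)oxy]labdan-8α-ol
Conditions: Ac2O, DMAP, pyridine, 40 °C
Reagents that add atoms: acetic anhydride, CC(=O)OC(C)=O
Why: DMAP-catalysed acetylation distinguishes the secondary 6β-alcohol from the tertiary 8α-alcohol; gentle warming is allowed for because the 6β-hydroxyl is syn-axial to three methyl groups.

Step 19
Reactants: 27 (13S)-6β-acetoxy-15-[(tert-butyldimethylsilyl)oxy]labdan-8α-ol
Product: 28 (13S)-6β-acetoxylabdane-8α,15-diol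
Conditions: HF·pyridine, THF/pyridine, 0 °C → rt
Reagents that add atoms: none
Why: Fluoride cleavage of the primary silyl ether under buffered, non-basic conditions that spare the acetate and the tertiary alcohol.

Step 20
Reactants: 28 (13S)-6β-acetoxylabdane-8α,15-diol
Product: 29 (13S)-6β-acetoxy-8α-hydroxylabdan-15-oic acid
Conditions: TEMPO (cat.), PhI(OAc)2, MeCN/H2O (1:1), rt
Reagents that add atoms: water, O
Why: Oxoammonium oxidation of the primary alcohol through the aldehyde hydrate to the acid; the tertiary alcohol cannot be oxidised and the acetate is stable.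

Step 21
Reactants: 29 (13S)-6β-acetoxy-8α-hydroxylabdan-15-oic acid
Product: 30 methyl (13S)-6β-acetoxy-8α-hydroxylabdan-15-oate
Conditions: TMSCHN2, toluene/MeOH, 0 °C
Reagents that add atoms: trimethylsilyldiazomethane, C[Si](C)(C)C=[N+]=[N-]
Why: Methylation of the carboxylic acid under neutral conditions, so that neither the acetate nor the tertiary alcohol is touched.

## Compound list

1 | β-cyclocitral (2,6,6-trimethylcyclohex-1-ene-1-carbaldehyde) | CC1=C(C=O)C(C)(C)CCC1 | starting material
2 | rac-1-(2,6,6-trimethylcyclohex-1-en-1-yl)ethan-1-ol (racemic) | CC(O)C1=C(C)CCCC1(C)C | intermediate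
3 | 1-(2,6,6-trimethylcyclohex-1-en-1-yl)ethan-1-one | CC(=O)C1=C(C)CCCC1(C)C | intermediate
4 | (R)-1-(2,6,6-trimethylcyclohex-1-en-1-yl)ethan-1-ol | C[C@@H](O)C1=C(C)CCCC1(C)C | intermediate
5 | (S)-citronellol | OCC[C@@H](C)CCC=C(C)C | starting material
6 | (S)-tert-butyl[(3,7-dimethyloct-6-en-1-yl)oxy]dimethylsilane | CC(C)(C)[Si](C)(C)OCC[C@@H](C)CCC=C(C)C | intermediate
7 | (S)-6-[(tert-butyldimethylsilyl)oxy]-4-methylhexanal | CC(C)(C)[Si](C)(C)OCC[C@@H](C)CCC=O | intermediate
8 | (S)-6-[(tert-butyldimethylsilyl)oxy]-4-methylhexan-1-ol | CC(C)(C)[Si](C)(C)OCC[C@@H](C)CCCO | intermediate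
9 | (S)-[(6-bromo-3-methylhexyl)oxy](tert-butyl)dimethylsilane | CC(C)(C)[Si](C)(C)OCC[C@@H](C)CCCBr | intermediate
10 | Grignard reagent of 9, (S)-{6-[(tert-butyldimethylsilyl)oxy]-4-methylhexyl}magnesium bromide | CC(C)(C)[Si](C)(C)OCC[C@@H](C)CCC[Mg]Br | intermediate
11 | (S)-7-[(tert-butyldimethylsilyl)oxy]-5-methylheptanoic acid | CC(C)(C)[Si](C)(C)OCC[C@@H](C)CCCC(=O)O | intermediate
12 | (R)-1-(2,6,6-trimethylcyclohex-1-en-1-yl)ethyl (S)-7-[(tert-butyldimethylsilyl)oxy]-5-methylheptanoate | CC(C)(C)[Si](C)(C)OCC[C@@H](C)CCCC(=O)O[C@H](C)C1=C(C)CCCC1(C)C | intermediate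
13 | (Z)-tert-butyldimethylsilyl ketene acetal of 12 (C11 chain cis to the silyloxy group) | CC(C)(C)[Si](C)(C)OCC[C@@H](C)CC/C=C(/O[C@H](C)C1=C(C)CCCC1(C)C)O[Si](C)(C)C(C)(C)C | intermediate
14 | tert-butyldimethylsilyl ester of acid 15 | CC(C)(C)[Si](C)(C)OCC[C@@H](C)CC[C@@H](C(=O)O[Si](C)(C)C(C)(C)C)[C@@]1(C)CCCC(C)(C)/C1=C\C | intermediate
15 | (2R,5S)-7-[(tert-butyldimethylsilyl)oxy]-2-[(1R,2E)-2-ethylidene-1,3,3-trimethylcyclohexyl]-5-methylheptanoic acid (15-silyloxy-17-nor-7,8-secolabd-5-en-8-oic acid) | CC(C)(C)[Si](C)(C)OCC[C@@H](C)CC[C@@H](C(=O)O)[C@@]1(C)CCCC(C)(C)/C1=C\C | intermediate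
16 | alkylborane from 15 (C6–BH2 and C8–O–BH2; representative organoborane, configuration as in 17) | CC(C)(C)[Si](C)(C)OCC[C@@H](C)CC[C@@H](COB)[C@@]1(C)CCCC(C)(C)[C@@H]1[C@@H](C)B | intermediate
17 | (2R,5S)-7-[(tert-butyldimethylsilyl)oxy]-2-{(1R,2S)-2-[(1R)-1-hydroxyethyl]-1,3,3-trimethylcyclohexyl}-5-methylheptan-1-ol | CC(C)(C)[Si](C)(C)OCC[C@@H](C)CC[C@@H](CO)[C@@]1(C)CCCC(C)(C)[C@@H]1[C@@H](C)O | intermediate
18 | 15-[(tert-butyldimethylsilyl)oxy]-6,8-epoxy-17-nor-7,8-secolabdan-8-ol (δ-lactol: oxane ring O–C6–C5–C10–C9–C8 trans-fused to ring A, hydroxyl on C8, both C8 epimers; C5, C6, C9, C10 and C13 as in 17) | CC(C)(C)[Si](C)(C)OCC[C@@H](C)CC[C@@H](C2O)[C@@]1(C)CCCC(C)(C)[C@@H]1[C@@H](C)O2 | intermediate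
19 | dimethyl (1-diazo-2-oxopropyl)phosphonate | CC(=O)C(=[N+]=[N-])P(=O)(OC)OC | starting material
20 | (5S,6R,9S,10R,13S)-15-[(tert-butyldimethylsilyl)oxy]-7,8-secolabd-8(17)-yn-6-ol | CC(C)(C)[Si](C)(C)OCC[C@@H](C)CC[C@@H](C#C)[C@@]1(C)CCCC(C)(C)[C@@H]1[C@@H](C)O | intermediate
21 | (5S,9S,10R,13S)-15-[(tert-butyldimethylsilyl)oxy]-7,8-secolabd-8(17)-yn-6-one | CC(C)(C)[Si](C)(C)OCC[C@@H](C)CC[C@@H](C#C)[C@@]1(C)CCCC(C)(C)[C@@H]1C(C)=O | intermediate
22 | (5S,9S,10R,13S)-6,15-bis[(tert-butyldimethylsilyl)oxy]-7,8-secolabd-6-en-8(17)-yne | CC(C)(C)[Si](C)(C)OCC[C@@H](C)CC[C@@H](C#C)[C@@]1(C)CCCC(C)(C)[C@@H]1C(=C)O[Si](C)(C)C(C)(C)C | intermediate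
23 | (13S)-15-[(tert-butyldimethylsilyl)oxy]labd-8(17)-en-6-one | CC(C)(C)[Si](C)(C)OCC[C@@H](C)CC[C@@H]1[C@@]2(C)CCCC(C)(C)[C@@H]2C(=O)CC1=C | intermediate
24 | (13S)-15-[(tert-butyldimethylsilyl)oxy]-8α,17-epoxylabdan-6-one | CC(C)(C)[Si](C)(C)OCC[C@@H](C)CC[C@@H]1[C@@]2(C)CCCC(C)(C)[C@@H]2C(=O)C[C@@]1(C3)O3 | intermediate
25 | (13S)-15-[(tert-butyldimethylsilyl)oxy]-8α,17-epoxylabdan-6β-ol | CC(C)(C)[Si](C)(C)OCC[C@@H](C)CC[C@@H]1[C@@]2(C)CCCC(C)(C)[C@@H]2[C@H](O)C[C@@]1(C3)O3 | intermediate
26 | (13S)-15-[(tert-butyldimethylsilyl)oxy]labdane-6β,8α-diol | CC(C)(C)[Si](C)(C)OCC[C@@H](C)CC[C@@H]1[C@@]2(C)CCCC(C)(C)[C@@H]2[C@H](O)C[C@@]1(C)O | intermediate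
27 | (13S)-6β-acetoxy-15-[(tert-butyldimethylsilyl)oxy]labdan-8α-ol | CC(C)(C)[Si](C)(C)OCC[C@@H](C)CC[C@@H]1[C@@]2(C)CCCC(C)(C)[C@@H]2[C@H](OC(C)=O)C[C@@]1(C)O | intermediate
28 | (13S)-6β-acetoxylabdane-8α,15-diol | OCC[C@@H](C)CC[C@@H]1[C@@]2(C)CCCC(C)(C)[C@@H]2[C@H](OC(C)=O)C[C@@]1(C)O | intermediate
29 | (13S)-6β-acetoxy-8α-hydroxylabdan-15-oic acid | OC(=O)C[C@@H](C)CC[C@@H]1[C@@]2(C)CCCC(C)(C)[C@@H]2[C@H](OC(C)=O)C[C@@]1(C)O | intermediate
30 | methyl (13S)-6β-acetoxy-8α-hydroxylabdan-15-oate, (5S,6R,8R,9R,10S,13S) | COC(=O)C[C@@H](C)CC[C@@H]1[C@@]2(C)CCCC(C)(C)[C@@H]2[C@H](OC(C)=O)C[C@@]1(C)O | target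

## Step count and least certain steps

Total step count: 21. Longest linear sequence: 18 steps (steps 4–21, from (S)-citronellol 5); the branch from β-cyclocitral 1 runs 17 steps (steps 1–3 and 8–21).

Step 15 (key step). The 6-exo-dig closure may be slow enough that protodesilylation of the enol ether back to the ketone, or gold-mediated hydration of the alkyne, takes over; acid formed in the flask may also move the exocyclic alkene into conjugation. The fallback sets out from 21 and returns at 26; it makes the same C7–C8 bond by an aldol instead. The alkyne of 21 is hydrated in the Markovnikov sense (Ph3PAuNTf2, aqueous MeOH) to the 1,5-diketone F1. Intramolecular aldol condensation (KOH, MeOH), in which the C7 enolate attacks the less hindered C8 carbonyl, gives (13S)-15-silyloxylabd-7-en-6-one F2. Nucleophilic epoxidation (H2O2, NaOH) from the α face gives the 7α,8α-epoxy ketone F3. SmI2 in THF/MeOH at −78 °C cleaves the C7–O bond to give the 8α-hydroxy-6-ketone F4, and LiAlH4 reduces this from the α face to 26.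

Step 9. Leakage between chair and boat transition states, or incomplete control of the ketene acetal geometry, would give poor diastereoselectivity at C9; the rearrangement onto a tetrasubstituted alkene may also be slow. The fallback sets out from 12 and returns at 18; it puts C9 under thermodynamic control. The mixture of 15 and its C9 epimer F5 is carried through steps 10 and 11, giving the epimeric diol F6 and then the 9-epi-lactol F7 beside 18. DBU in toluene at 60 °C equilibrates C9 by ring opening and enolisation of the formyl group; the lactol with the side chain equatorial on the chair oxane ring, 18, is expected to predominate. The two lactols can in any case be separated at this stage and the minor one put through the same equilibration again.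

Step 11. Oxidation beyond the lactol to the δ-lactone, or incomplete conversion when the oxidant is limited, would leave a mixture of three oxidation levels. The fallback sets out from 17 and returns at 18; it overshoots deliberately and corrects the oxidation level with a hydride. Exhaustive oxidation of 17 with TEMPO (cat.) and PhI(OAc)2 in excess (CH2Cl2, rt) gives the trans-fused δ-lactone F8, a stable compound that can be purified. iBu2AlH (1.1 equiv) in CH2Cl2 at −78 °C then reduces the lactone to lactol 18.

Step 12. The hindered lactol may open too slowly, so that the diazophosphonate decomposes before homologation is complete; a slow reaction also gives the open aldehyde time to epimerise at C9. The fallback sets out from 17 and returns at 20; it bypasses the lactol and uses a free aldehyde with C6 protected. Both hydroxyls of 17 are silylated (Et3SiOTf, 2,6-lutidine) to the bis(triethylsilyl) ether F9. Swern oxidation, which converts primary triethylsilyl ethers directly into aldehydes and leaves the secondary one and the primary TBS ether, gives the aldehyde F10. Ohira–Bestmann homologation with 19 gives the alkyne F11, and PPTS in MeOH removes the secondary triethylsilyl group to give 20.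

Step 3. The twisted ketone, substituted on both sides of the ring carbon, may bind the oxazaborolidine poorly, giving slow reduction or low enantioselectivity. The fallback sets out from 2 and returns at 4; it replaces asymmetric reduction by kinetic resolution. Racemic 2 is acylated with vinyl acetate and Candida antarctica lipase B, which should convert the (R)-enantiomer into the (R)-acetate F12; after separation, methanolysis (K2CO3, MeOH) gives 4.

Step 16. Facial selectivity of the peracid on the exocyclic alkene may be insufficient, and the β,γ-epoxy ketone may open by enolisation during handling. The fallback sets out from 23 and returns at 26; it uses a bulkier oxidant. Dihydroxylation with OsO4 (cat.) and N-methylmorpholine N-oxide from the α face gives the 8α,17-dihydroxy-6-ketone F13. TsCl in pyridine sulfonylates only the primary hydroxyl to give the tosylate F14. LiAlH4 then reduces the ketone from the α face and the C17 tosylate (directly or through 25) to give 26.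

## Further compounds

F1 | step 15 | (5S,9R,10R,13S)-15-[(tert-butyldimethylsilyl)oxy]-7,8-secolabdane-6,8-dione | CC(C)(C)[Si](C)(C)OCC[C@@H](C)CC[C@@H](C(C)=O)[C@@]1(C)CCCC(C)(C)[C@@H]1C(C)=O
F2 | step 15 | (13S)-15-[(tert-butyldimethylsilyl)oxy]labd-7-en-6-one | CC(C)(C)[Si](C)(C)OCC[C@@H](C)CC[C@@H]1[C@@]2(C)CCCC(C)(C)[C@@H]2C(=O)C=C1C
F3 | step 15 | (13S)-15-[(tert-butyldimethylsilyl)oxy]-7α,8α-epoxylabdan-6-one | CC(C)(C)[Si](C)(C)OCC[C@@H](C)CC[C@@H]1[C@@]2(C)CCCC(C)(C)[C@@H]2C(=O)[C@H]3O[C@@]13C
F4 | step 15 | (13S)-15-[(tert-butyldimethylsilyl)oxy]-8α-hydroxylabdan-6-one | CC(C)(C)[Si](C)(C)OCC[C@@H](C)CC[C@@H]1[C@@]2(C)CCCC(C)(C)[C@@H]2C(=O)C[C@@]1(C)O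
F5 | step 9 | C9 epimer of acid 15 | CC(C)(C)[Si](C)(C)OCC[C@@H](C)CC[C@H](C(=O)O)[C@@]1(C)CCCC(C)(C)/C1=C\C
F6 | step 9 | C9 epimer of diol 17 | CC(C)(C)[Si](C)(C)OCC[C@@H](C)CC[C@H](CO)[C@@]1(C)CCCC(C)(C)[C@@H]1[C@@H](C)O
F7 | step 9 | C9 epimer of lactol 18 (both C8 epimers) | CC(C)(C)[Si](C)(C)OCC[C@@H](C)CC[C@H](C2O)[C@@]1(C)CCCC(C)(C)[C@@H]1[C@@H](C)O2
F8 | step 11 | (5S,6R,9R,10S,13S)-15-[(tert-butyldimethylsilyl)oxy]-17-nor-7,8-secolabdan-8,6-olide (trans-fused δ-lactone, C8 carbonyl to C6 oxygen) | CC(C)(C)[Si](C)(C)OCC[C@@H](C)CC[C@@H](C2=O)[C@@]1(C)CCCC(C)(C)[C@@H]1[C@@H](C)O2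
F9 | step 12 | 6,8-bis(triethylsilyl) ether of diol 17 | CC(C)(C)[Si](C)(C)OCC[C@@H](C)CC[C@@H](CO[Si](CC)(CC)CC)[C@@]1(C)CCCC(C)(C)[C@@H]1[C@@H](C)O[Si](CC)(CC)CC
F10 | step 12 | 15-[(tert-butyldimethylsilyl)oxy]-6-[(triethylsilyl)oxy]-17-nor-7,8-secolabdan-8-al | CC(C)(C)[Si](C)(C)OCC[C@@H](C)CC[C@@H](C=O)[C@@]1(C)CCCC(C)(C)[C@@H]1[C@@H](C)O[Si](CC)(CC)CC
F11 | step 12 | 6-O-triethylsilyl ether of alkynol 20 | CC(C)(C)[Si](C)(C)OCC[C@@H](C)CC[C@@H](C#C)[C@@]1(C)CCCC(C)(C)[C@@H]1[C@@H](C)O[Si](CC)(CC)CC
F12 | step 3 | (R)-1-(2,6,6-trimethylcyclohex-1-en-1-yl)ethyl acetate | CC(=O)O[C@H](C)C1=C(C)CCCC1(C)C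
F13 | step 16 | (13S)-15-[(tert-butyldimethylsilyl)oxy]-8α,17-dihydroxylabdan-6-one | CC(C)(C)[Si](C)(C)OCC[C@@H](C)CC[C@@H]1[C@@]2(C)CCCC(C)(C)[C@@H]2C(=O)C[C@@]1(CO)O
F14 | step 16 | 17-O-(4-methylbenzenesulfonate) of F13 | CC(C)(C)[Si](C)(C)OCC[C@@H](C)CC[C@@H]1[C@@]2(C)CCCC(C)(C)[C@@H]2C(=O)C[C@@]1(COS(=O)(=O)c3ccc(C)cc3)O
A1 | alternative 1 | methyl (3S)-6-(dimethylcarbamoyl)-3,7-dimethyloct-7-enoate (both C6 epimers) | C=C(C)C(CC[C@H](C)CC(=O)OC)C(=O)N(C)C
A2 | alternative 1 | 1,3,3-trimethylcyclohex-1-ene | CC1=CC(C)(C)CCC1
A3 | alternative 1 | methyl (3S)-3-methyl-5-[1,5,5-trimethyl-7-oxo-8-(prop-1-en-2-yl)bicyclo[4.2.0]octan-8-yl]pentanoate (cis-fused cyclobutanone) | C=C(C)[C@]1(CC[C@H](C)CC(=O)OC)[C@@]2(C)CCCC(C)(C)[C@H]2C1=O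
A4 | alternative 2 | methyl (E)-3-{2-[1-(tert-butyldimethylsilyloxy)-3-oxobutyl]-1,3,3-trimethylcyclohexyl}prop-2-enoate (C5, C6, C10 as in the target) | COC(=O)/C=C/[C@@]1(C)CCCC(C)(C)[C@@H]1[C@H](O[Si](C)(C)C(C)(C)C)CC(C)=O
A5 | alternative 2 | methyl 6β-(tert-butyldimethylsilyloxy)-8α-hydroxy-11-homodriman-12-oate | COC(=O)C[C@@H]1[C@@]2(C)CCCC(C)(C)[C@@H]2[C@H](O[Si](C)(C)C(C)(C)C)C[C@@]1(C)O
A6 | alternative 3 | tert-butyldimethyl{[1-(2,6,6-trimethylcyclohex-1-en-1-yl)ethenyl]oxy}silane | C=C(O[Si](C)(C)C(C)(C)C)C1=C(C)CCCC1(C)C
A7 | alternative 3 | (R)-pantolactone buta-2,3-dienoate | C=C=CC(=O)O[C@H]1C(=O)OCC1(C)C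
A8 | alternative 3 | pantolactonyl 6-(tert-butyldimethylsilyloxy)drima-5,8(17)-dien-11-oate (9β ester, 10β methyl) | CC3(C)COC(=O)[C@@H]3OC(=O)[C@@H]1[C@@]2(C)CCCC(C)(C)C2=C(O[Si](C)(C)C(C)(C)C)CC1=C
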